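## Retrosynthetic overview

1. The target flavanone is released last from its tris-MOM/TBS-protected form by mild acid.
2. Ring C is disconnected at O1–C8a and C4–C4a together: an (S)-β-silyloxy methyl ester carrying the complete ring B/ring D unit is joined to 3,5-bis(methoxymethoxy)benzyne. The alkoxide adds to the aryne, and the aryl anion so formed closes ring C on the ester carbon.
3. Enabling feature: in ring A the ether oxygen O1 and the ketone carbon C4 sit on the adjacent carbons C8a and C4a, and C4a is flanked on its other side by the oxygen at C5. Ring A is therefore the vicinal O,C-adduct of a 3,5-dioxygenated benzyne whose C5 oxygen sends the oxygen nucleophile to C8a and the carbanion to C4a.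
4. The β-hydroxy ester (C2 stereocentre) comes from the ring B methyl ester by crossed Claisen condensation and asymmetric transfer hydrogenation. The prenyl group comes from an aromatic Claisen rearrangement, and the ring D carbinol from Jacobsen–Katsuki epoxidation of a chromene followed by hydrogenolysis.
5. Order of ring formation: ring D on ring B first (steps 3–5), ring C last, fused to ring A in the same operation (step 17).

Key step: step 17

Remark: the SMILES is read as (2S) at the flavanone carbon and (3S) at the carbinol of the dimethyldihydropyran ring (ring D); flavanone locants are used for rings A and C, chromane locants for the ring B/ring D unit; MOM = methoxymethyl, TBS = tert-butyldimethylsilyl, TMS = trimethylsilyl, prenyl = 3-methylbut-2-en-1-yl.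

## Route

Step 1
Reactants: 1 methyl 3,4-dihydroxybenzoate; 2 3-chloro-3-methylbut-1-yne
Product: 3 methyl 3-hydroxy-4-[(2-methylbut-3-yn-2-yl)oxy]benzoate
Conditions: 2 (1.2 equiv), K2CO3 (1.1 equiv), KI, CuI (cat.), DMF, 60 °C, argon
Reagents that add atoms: none
Why: Williamson-type O-alkylation with a tertiary propargylic chloride (copper-assisted), in which the 4-OH, para to the ester and therefore the more acidic phenol, is ionised first under limiting carbonate and should be alkylated selectively.

Step 2
Reactants: 3 methyl 3-hydroxy-4-[(2-methylbut-3-yn-2-yl)oxy]benzoate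
Product: 4 methyl 3-(benzyloxy)-4-[(2-methylbut-3-yn-2-yl)oxy]benzoate
Conditions: BnBr, K2CO3, DMF, rt
Reagents that add atoms: benzyl bromide, BrCc1ccccc1
Why: Williamson ether synthesis that masks the remaining phenol for the oxidation in step 4 with a group that step 5 removes at no extra cost.

Step 3
Reactants: 4 methyl 3-(benzyloxy)-4-[(2-methylbut-3-yn-2-yl)oxy]benzoate
Product: 5 methyl 8-(benzyloxy)-2,2-dimethyl-2H-chromene-6-carboxylate
Conditions: N,N-diethylaniline, 190 °C
Reagents that add atoms: none
Why: thermal aryl propargyl ether rearrangement (propargyl Claisen rearrangement, 1,5-hydrogen shift and oxa-6π electrocyclisation) should close ring D as a 2,2-dimethylchromene at the only ortho carbon that can rearomatise, the other one carrying the benzyloxy group.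

Step 4
Reactants: 5 methyl 8-(benzyloxy)-2,2-dimethyl-2H-chromene-6-carboxylate
Product: 6 methyl (3S,4S)-8-(benzyloxy)-3,4-epoxy-2,2-dimethylchromane-6-carboxylate
Conditions: [(S,S)-salen]MnCl (salen = N,N'-bis(3,5-di-tert-butylsalicylidene)cyclohexane-1,2-diamine dianion, 3 mol%), aq. NaOCl (pH 11.3, Na2HPO4), 4-phenylpyridine N-oxide (cat.), CH2Cl2, 0 °C
Reagents that add atoms: sodium hypochlorite, [Na+].[O-]Cl
Why: Jacobsen–Katsuki epoxidation of a 2,2-dimethylchromene, a privileged cis-olefin class for this catalyst, in which the (S,S) ligand is expected to direct oxo transfer to the face that gives the (3S,4S)-epoxide and so fixes the future carbinol centre of ring D.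

Step 5
Reactants: 6 methyl (3S,4S)-8-(benzyloxy)-3,4-epoxy-2,2-dimethylchromane-6-carboxylate
Product: 7 methyl (3S)-3,8-dihydroxy-2,2-dimethylchromane-6-carboxylate
Conditions: H2 (1 atm), Pd/C (10%), EtOAc, rt
Reagents that add atoms: none
Why: palladium-catalysed hydrogenolysis should cleave the benzylic C4–O bond of the epoxide and the O-benzyl ether in one operation while the C3–O bond is untouched, so the (3S) configuration is retained.

Step 6
Reactants: 7 methyl (3S)-3,8-dihydroxy-2,2-dimethylchromane-6-carboxylate; 2 3-chloro-3-methylbut-1-yne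
Product: 8 methyl (3S)-3-hydroxy-2,2-dimethyl-8-[(2-methylbut-3-yn-2-yl)oxy]chromane-6-carboxylate
Conditions: 2 (1.3 equiv), CuCl2·2H2O (1 mol%), DBU (1.3 equiv), MeCN, 0 °C
Reagents that add atoms: none
Why: copper-catalysed propargylic O-alkylation of a phenol, chemoselective because DBU ionises the phenol but not the hindered secondary alcohol.

Step 7
Reactants: 8 methyl (3S)-3-hydroxy-2,2-dimethyl-8-[(2-methylbut-3-yn-2-yl)oxy]chromane-6-carboxylate
Product: 9 methyl (3S)-3-hydroxy-2,2-dimethyl-8-[(2-methylbut-3-en-2-yl)oxy]chromane-6-carboxylate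
Conditions: H2 (1 atm), Pd/CaCO3 poisoned with Pb(OAc)2 (Lindlar catalyst), quinoline, EtOAc, rt
Reagents that add atoms: none
Why: Lindlar semi-hydrogenation should stop at the terminal alkene and give the 1,1-dimethylallyl aryl ether needed for the sigmatropic shift.

Step 8
Reactants: 9 methyl (3S)-3-hydroxy-2,2-dimethyl-8-[(2-methylbut-3-en-2-yl)oxy]chromane-6-carboxylate
Product: 10 methyl (3S)-3,8-dihydroxy-2,2-dimethyl-7-(3-methylbut-2-en-1-yl)chromane-6-carboxylate
Conditions: toluene, 120 °C (sealed tube)
Reagents that add atoms: none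
Why: aromatic Claisen rearrangement ([3,3]-sigmatropic) of the 1,1-dimethylallyl ether should deliver the allyl unit with transposition as a linear prenyl group to C7, the only ortho position able to rearomatise, without touching the carbinol stereocentre.

Step 9
Reactants: 10 methyl (3S)-3,8-dihydroxy-2,2-dimethyl-7-(3-methylbut-2-en-1-yl)chromane-6-carboxylate
Product: 11 methyl (3S)-3-hydroxy-8-(methoxymethoxy)-2,2-dimethyl-7-(3-methylbut-2-en-1-yl)chromane-6-carboxylate
Conditions: MOMCl (1.2 equiv), K2CO3, acetone, rt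
Reagents that add atoms: chloromethyl methyl ether, COCCl
Why: phenoxide O-alkylation (Williamson type), selective because carbonate does not ionise the secondary alcohol.

Step 10
Reactants: 11 methyl (3S)-3-hydroxy-8-(methoxymethoxy)-2,2-dimethyl-7-(3-methylbut-2-en-1-yl)chromane-6-carboxylate
Product: 12 methyl (3S)-3-[(tert-butyldimethylsilyl)oxy]-8-(methoxymethoxy)-2,2-dimethyl-7-(3-methylbut-2-en-1-yl)chromane-6-carboxylate
Conditions: TBSCl, imidazole, DMAP (cat.), DMF, 50 °C
Reagents that add atoms: tert-butyldimethylsilyl chloride, CC(C)(C)[Si](C)(C)Cl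
Why: silylation of the hindered secondary alcohol gives an ether that should survive enolate, formic acid/amine and fluoride conditions at a neopentyl-type position and fall together with the MOM groups at the end.

Step 11
Reactants: 12 methyl (3S)-3-(TBS-oxy)-8-(MOM-oxy)-2,2-dimethyl-7-prenylchromane-6-carboxylate; 13 methyl acetate
Product: 15 methyl 3-[(3S)-3-[(tert-butyldimethylsilyl)oxy]-8-(methoxymethoxy)-2,2-dimethyl-7-(3-methylbut-2-en-1-yl)chroman-6-yl]-3-oxopropanoate, via lithium enolate of methyl acetate 14 (not isolated)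
Conditions: LDA (3.0 equiv), 13 (3.3 equiv), THF, −78 °C; then 12, −78 → −20 °C; aq. NH4Cl
Reagents that add atoms: none
Why: crossed Claisen condensation of a non-enolisable aryl ester with a preformed ester enolate, driven by deprotonation of the β-keto ester, the enolate being made with a slight excess of 13 so that no free amide base remains to metalate the benzylic–allylic CH2.

Step 12
Reactants: 15 methyl 3-[(3S)-3-(TBS-oxy)-8-(MOM-oxy)-2,2-dimethyl-7-prenylchroman-6-yl]-3-oxopropanoate
Product: 16 methyl (3S)-3-[(3S)-3-[(tert-butyldimethylsilyl)oxy]-8-(methoxymethoxy)-2,2-dimethyl-7-(3-methylbut-2-en-1-yl)chroman-6-yl]-3-hydroxypropanoate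
Conditions: RuCl(p-cymene)[(S,S)-TsDPEN] (1 mol%), HCO2H/Et3N (5:2), DMF, 30 °C
Reagents that add atoms: none
Why: Noyori–Ikariya asymmetric transfer hydrogenation of an aryl β-keto ester, in which the (S,S) ligand is expected to deliver hydride to the Re face of the aryl ketone (CH–π contact of the aryl group with the cymene ligand) and so set the (S)-carbinol that becomes C2 of the flavanone, without touching the prenyl olefin.

Step 13
Reactants: 16 methyl (3S)-3-[(3S)-3-(TBS-oxy)-8-(MOM-oxy)-2,2-dimethyl-7-prenylchroman-6-yl]-3-hydroxypropanoate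
Product: 17 methyl (3S)-3-[(3S)-3-[(tert-butyldimethylsilyl)oxy]-8-(methoxymethoxy)-2,2-dimethyl-7-(3-methylbut-2-en-1-yl)chroman-6-yl]-3-[(trimethylsilyl)oxy]propanoate
Conditions: TMSCl, imidazole, CH2Cl2, 0 °C; filtration through Et3N-deactivated silica
Reagents that add atoms: chlorotrimethylsilane, C[Si](C)(C)Cl
Why: O-silylation turns the carbinol into a fluoride-labile TMS ether, the latent proton-free alkoxide that step 17 requires.

Step 14
Reactants: 18 phloroglucinol
Product: 19 3,5-bis(methoxymethoxy)phenol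
Conditions: MOMCl (2.0 equiv), i-Pr2NEt, DMF, 0 °C → rt
Reagents that add atoms: chloromethyl methyl ether, COCCl
Why: statistical double O-alkylation of a threefold symmetric triol, from which the bis-ether is separated by chromatography.

Step 15
Reactants: 19 3,5-bis(methoxymethoxy)phenol
Product: 20 2-bromo-3,5-bis(methoxymethoxy)phenol
Conditions: NBS (1.0 equiv), CH2Cl2, −78 → −40 °C
Reagents that add atoms: N-bromosuccinimide, O=C1CCC(=O)N1Br
Why: electrophilic aromatic bromination, expected to go ortho to the free hydroxyl in a non-polar solvent at low temperature (hydrogen-bond delivery of NBS, two equivalent ortho sites, and a para site crowded between two MOM ethers).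

Step 16
Reactants: 20 2-bromo-3,5-bis(methoxymethoxy)phenol
Product: 24 3,5-bis(methoxymethoxy)-2-(trimethylsilyl)phenyl trifluoromethanesulfonate, via aryl trimethylsilyl ether 21 (not isolated), via aryllithium 22 (not isolated), via lithium silylphenoxide 23 (not isolated)
Conditions: HMDS, THF, 70 °C, then evaporation; n-BuLi, THF, −100 → −78 °C; Tf2O, −100 °C → rt
Reagents that add atoms: hexamethyldisilazane, C[Si](C)(C)N[Si](C)(C)C; trifluoromethanesulfonic anhydride, O=S(=O)(OS(=O)(=O)C(F)(F)F)C(F)(F)F
Why: O-silylation, bromine–lithium exchange, 1,3 O→C silyl shift (retro-Brook rearrangement) and O-triflation, the standard sequence to ortho-silylaryl triflate aryne precursors.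

Step 17
Reactants: 17 methyl (3S)-3-[(3S)-3-(TBS-oxy)-8-(MOM-oxy)-2,2-dimethyl-7-prenylchroman-6-yl]-3-(TMS-oxy)propanoate; 24 3,5-bis(methoxymethoxy)-2-(trimethylsilyl)phenyl trifluoromethanesulfonate
Product: 28 (2S)-2-[(3S)-3-[(tert-butyldimethylsilyl)oxy]-8-(methoxymethoxy)-2,2-dimethyl-7-(3-methylbut-2-en-1-yl)chroman-6-yl]-5,7-bis(methoxymethoxy)chroman-4-one, via aryne 25 (not isolated), via cesium alkoxide 26 (not isolated), via aryl cesium adduct 27 (not isolated)
Conditions: CsF (4 equiv), 18-crown-6 (0.2 equiv), THF, 0 °C → rt; 24 (1.5 equiv) added slowly; pH 7 buffer quench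
Reagents that add atoms: none
Why: Proposed new method: fluoride unmasks in a proton-free medium both the cesium alkoxide 26 (from the O–SiMe3 group) and the aryne 25 (from 24); the alkoxide adds to the aryne carbon remote from the flanking methoxymethoxy group (future C8a), because a 3-alkoxy substituent distorts the triple bond so that the carbanion develops on the carbon next to oxygen (future C4a), giving 27. The carbanion of 27 then attacks the methyl ester carbonyl in a 6-exo-trig acyl substitution that forms the C4–C4a bond and closes ring C, and the expelled methoxide is silylated by Me3SiF or by excess 24. The closest known reaction type is the fluoride-mediated annulation of arynes with ortho-hydroxy-, ortho-mercapto- and ortho-aminobenzoate esters to xanthones, thioxanthones and acridones (heteroatom addition to the aryne, then trapping of the aryl anion by the ester); the new element is an aliphatic β-silyloxy ester as the O,C-donor, which turns that annulation into a chroman-4-one synthesis. No stereocentre is created: C2 keeps the S configuration set in step 12 because its C–O bond is never broken, and its integrity depends on the alkoxide being captured by the aryne before retro-aldol cleavage and on the ketone not being ring-opened by base, which the low standing concentration of alkoxide, the low temperature and the weakly basic fluoride are meant to secure. The selectivities needed are regioselective addition (O to C8a, C to C4a), secured by the C5 oxygen beside the triple bond, and acyl trapping in preference to protonation of the aryl anion, secured by the absence of O–H bonds and by the six-membered transition state.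

Step 18
Reactants: 28 (2S)-2-[(3S)-3-(TBS-oxy)-8-(MOM-oxy)-2,2-dimethyl-7-prenylchroman-6-yl]-5,7-bis(MOM-oxy)chroman-4-one
Product: 29 (2S)-2-[(3S)-3,8-dihydroxy-2,2-dimethyl-7-(3-methylbut-2-en-1-yl)chroman-6-yl]-5,7-dihydroxychroman-4-one (the target flavanone)
Conditions: 3 M aq. HCl/MeOH (1:5), 40 °C
Reagents that add atoms: none
Why: acid-catalysed acetal exchange should remove the three aryl MOM ethers and methanolysis the TBS ether (global deprotection) under conditions mild enough to leave the prenyl group, the tertiary alkyl aryl ether of ring D and the C2 stereocentre untouched.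

## Compound list

1 | methyl 3,4-dihydroxybenzoate | COC(=O)c1ccc(O)c(O)c1 | starting material
2 | 3-chloro-3-methylbut-1-yne | CC(C)(Cl)C#C | starting material
3 | methyl 3-hydroxy-4-[(2-methylbut-3-yn-2-yl)oxy]benzoate | COC(=O)c1ccc(OC(C)(C)C#C)c(O)c1 | intermediate
4 | methyl 3-(benzyloxy)-4-[(2-methylbut-3-yn-2-yl)oxy]benzoate | COC(=O)c1ccc(OC(C)(C)C#C)c(OCc2ccccc2)c1 | intermediate
5 | methyl 8-(benzyloxy)-2,2-dimethyl-2H-chromene-6-carboxylate | COC(=O)c1cc2c(c(OCc3ccccc3)c1)OC(C)(C)C=C2 | intermediate
6 | methyl (3S,4S)-8-(benzyloxy)-3,4-epoxy-2,2-dimethylchromane-6-carboxylate | COC(=O)c1cc2c(c(OCc3ccccc3)c1)OC(C)(C)[C@H]4O[C@H]42 | intermediate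
7 | methyl (3S)-3,8-dihydroxy-2,2-dimethylchromane-6-carboxylate | COC(=O)c1cc2c(c(O)c1)OC(C)(C)[C@@H](O)C2 | intermediate
8 | methyl (3S)-3-hydroxy-2,2-dimethyl-8-[(2-methylbut-3-yn-2-yl)oxy]chromane-6-carboxylate | COC(=O)c1cc2c(c(OC(C)(C)C#C)c1)OC(C)(C)[C@@H](O)C2 | intermediate
9 | methyl (3S)-3-hydroxy-2,2-dimethyl-8-[(2-methylbut-3-en-2-yl)oxy]chromane-6-carboxylate | COC(=O)c1cc2c(c(OC(C)(C)C=C)c1)OC(C)(C)[C@@H](O)C2 | intermediate
10 | methyl (3S)-3,8-dihydroxy-2,2-dimethyl-7-(3-methylbut-2-en-1-yl)chromane-6-carboxylate | COC(=O)c1cc2c(c(O)c1CC=C(C)C)OC(C)(C)[C@@H](O)C2 | intermediate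
11 | methyl (3S)-3-hydroxy-8-(methoxymethoxy)-2,2-dimethyl-7-(3-methylbut-2-en-1-yl)chromane-6-carboxylate | COC(=O)c1cc2c(c(OCOC)c1CC=C(C)C)OC(C)(C)[C@@H](O)C2 | intermediate
12 | methyl (3S)-3-[(tert-butyldimethylsilyl)oxy]-8-(methoxymethoxy)-2,2-dimethyl-7-(3-methylbut-2-en-1-yl)chromane-6-carboxylate | COC(=O)c1cc2c(c(OCOC)c1CC=C(C)C)OC(C)(C)[C@@H](O[Si](C)(C)C(C)(C)C)C2 | intermediate
13 | methyl acetate | COC(C)=O | starting material
14 | lithium enolate of methyl acetate (lithium 1-methoxyethen-1-olate) | [Li+].[O-]C(=C)OC | intermediate (not isolated)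
15 | methyl 3-[(3S)-3-[(tert-butyldimethylsilyl)oxy]-8-(methoxymethoxy)-2,2-dimethyl-7-(3-methylbut-2-en-1-yl)chroman-6-yl]-3-oxopropanoate | COC(=O)CC(=O)c1cc2c(c(OCOC)c1CC=C(C)C)OC(C)(C)[C@@H](O[Si](C)(C)C(C)(C)C)C2 | intermediate
16 | methyl (3S)-3-[(3S)-3-[(tert-butyldimethylsilyl)oxy]-8-(methoxymethoxy)-2,2-dimethyl-7-(3-methylbut-2-en-1-yl)chroman-6-yl]-3-hydroxypropanoate | COC(=O)C[C@H](O)c1cc2c(c(OCOC)c1CC=C(C)C)OC(C)(C)[C@@H](O[Si](C)(C)C(C)(C)C)C2 | intermediate
17 | methyl (3S)-3-[(3S)-3-[(tert-butyldimethylsilyl)oxy]-8-(methoxymethoxy)-2,2-dimethyl-7-(3-methylbut-2-en-1-yl)chroman-6-yl]-3-[(trimethylsilyl)oxy]propanoate | COC(=O)C[C@H](O[Si](C)(C)C)c1cc2c(c(OCOC)c1CC=C(C)C)OC(C)(C)[C@@H](O[Si](C)(C)C(C)(C)C)C2 | intermediate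
18 | phloroglucinol (benzene-1,3,5-triol) | Oc1cc(O)cc(O)c1 | starting material
19 | 3,5-bis(methoxymethoxy)phenol | COCOc1cc(O)cc(OCOC)c1 | intermediate
20 | 2-bromo-3,5-bis(methoxymethoxy)phenol | COCOc1cc(O)c(Br)c(OCOC)c1 | intermediate
21 | [2-bromo-3,5-bis(methoxymethoxy)phenoxy]trimethylsilane | COCOc1cc(O[Si](C)(C)C)c(Br)c(OCOC)c1 | intermediate (not isolated)
22 | [2-lithio-3,5-bis(methoxymethoxy)phenoxy]trimethylsilane | COCOc1cc(O[Si](C)(C)C)c([Li])c(OCOC)c1 | intermediate (not isolated)
23 | lithium 3,5-bis(methoxymethoxy)-2-(trimethylsilyl)phenoxide | COCOc1cc([O-])c([Si](C)(C)C)c(OCOC)c1.[Li+] | intermediate (not isolated)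
24 | 3,5-bis(methoxymethoxy)-2-(trimethylsilyl)phenyl trifluoromethanesulfonate | COCOc1cc(OS(=O)(=O)C(F)(F)F)c([Si](C)(C)C)c(OCOC)c1 | intermediate
25 | 3,5-bis(methoxymethoxy)benzyne (1,2-didehydro-3,5-bis(methoxymethoxy)benzene) | COCOC1=CC(OCOC)=CC#C1 | intermediate (not isolated)
26 | cesium (1S)-1-[(3S)-3-[(tert-butyldimethylsilyl)oxy]-8-(methoxymethoxy)-2,2-dimethyl-7-(3-methylbut-2-en-1-yl)chroman-6-yl]-3-methoxy-3-oxopropan-1-olate | COC(=O)C[C@H]([O-])c1cc2c(c(OCOC)c1CC=C(C)C)OC(C)(C)[C@@H](O[Si](C)(C)C(C)(C)C)C2.[Cs+] | intermediate (not isolated)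
27 | cesium 2-{[(1S)-1-[(3S)-3-[(tert-butyldimethylsilyl)oxy]-8-(methoxymethoxy)-2,2-dimethyl-7-(3-methylbut-2-en-1-yl)chroman-6-yl]-3-methoxy-3-oxopropyl]oxy}-4,6-bis(methoxymethoxy)benzen-1-ide | COC(=O)C[C@H](Oc1cc(OCOC)cc(OCOC)[c-]1)c1cc2c(c(OCOC)c1CC=C(C)C)OC(C)(C)[C@@H](O[Si](C)(C)C(C)(C)C)C2.[Cs+] | intermediate (not isolated)
28 | (2S)-2-[(3S)-3-[(tert-butyldimethylsilyl)oxy]-8-(methoxymethoxy)-2,2-dimethyl-7-(3-methylbut-2-en-1-yl)chroman-6-yl]-5,7-bis(methoxymethoxy)chroman-4-one | CC(C)=CCc1c([C@@H]2CC(=O)c3c(OCOC)cc(OCOC)cc3O2)cc2c(c1OCOC)OC(C)(C)[C@@H](O[Si](C)(C)C(C)(C)C)C2 | intermediate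
29 | (2S)-2-[(3S)-3,8-dihydroxy-2,2-dimethyl-7-(3-methylbut-2-en-1-yl)chroman-6-yl]-5,7-dihydroxychroman-4-one | CC(C)=CCc1c([C@@H]2CC(=O)c3c(O)cc(O)cc3O2)cc2c(c1O)OC(C)(C)[C@@H](O)C2 | target

## Step count and risks

Total step count: 18. Longest linear sequence: 15 steps (steps 1–13, 17 and 18).

**Step 17 (proposed new method).** What may go wrong: retro-aldol fragmentation or β-elimination of the liberated alkoxide before it meets the aryne, protonation of the aryl anion before it is trapped by the ester, or base-induced opening of ring C that erodes the configuration at C2. The fallback uses known chemistry and closes the same C4–C4a bond by a Parham cyclisation. It sets out from 15, which is reduced with the enantiomeric catalyst RuCl(p-cymene)[(R,R)-TsDPEN] (HCO2H/Et3N) to the (3R)-β-hydroxy ester F1. A Mitsunobu reaction of the (3R)-β-hydroxy ester F1 with bromophenol 20 (PPh3, DIAD, toluene, 0 °C) should give, with inversion, the (3S)-configured 2-bromoaryl ether F2. Bromine–lithium exchange (n-BuLi, THF, −100 °C) followed by intramolecular acylation by the methyl ester, quenched cold with AcOH, returns to the route at 28.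

**Step 11.** What may go wrong: sluggish acyl substitution at the hindered, electron-rich ortho-substituted benzoate, with self-condensation of the acetate enolate or lateral metalation of the benzylic–allylic CH2 taking over. The fallback replaces the enolate condensation by a decarboxylative acylation. It sets out from 12, which is saponified (LiOH, THF/MeOH/H2O, 50 °C) to the carboxylic acid F3. Activation with 1,1'-carbonyldiimidazole (THF, rt) gives, in the flask, the acyl imidazolide F4. C-acylation of potassium methyl malonate (MgCl2, Et3N, THF) gives the acylmalonic half-ester F5, which loses CO2 on acidic work-up and returns to the route at 15.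

**Step 18.** What may go wrong: acid-promoted cyclisation of the prenyl group onto the neighbouring phenol once it is unmasked, or acid-promoted opening of ring C with loss of configuration at C2. The fallback unmasks in two orthogonal, non-protic stages. It sets out from 28: buffered HF·pyridine (pyridine, THF, 0 °C → rt) removes the TBS group to give the tris-MOM alcohol F6. The aryl MOM ethers of the tris-MOM alcohol F6 are then cleaved with TMSOTf/2,2'-bipyridyl (MeCN, 0 °C) followed by water, which arrives at 29.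

Further compounds

F1 | step 17 | methyl (3R)-3-[(3S)-3-[(tert-butyldimethylsilyl)oxy]-8-(methoxymethoxy)-2,2-dimethyl-7-(3-methylbut-2-en-1-yl)chroman-6-yl]-3-hydroxypropanoate | COC(=O)C[C@@H](O)c1cc2c(c(OCOC)c1CC=C(C)C)OC(C)(C)[C@@H](O[Si](C)(C)C(C)(C)C)C2
F2 | step 17 | methyl (3S)-3-[2-bromo-3,5-bis(methoxymethoxy)phenoxy]-3-[(3S)-3-[(tert-butyldimethylsilyl)oxy]-8-(methoxymethoxy)-2,2-dimethyl-7-(3-methylbut-2-en-1-yl)chroman-6-yl]propanoate | COC(=O)C[C@H](Oc1cc(OCOC)cc(OCOC)c1Br)c1cc2c(c(OCOC)c1CC=C(C)C)OC(C)(C)[C@@H](O[Si](C)(C)C(C)(C)C)C2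
F3 | step 11 | (3S)-3-[(tert-butyldimethylsilyl)oxy]-8-(methoxymethoxy)-2,2-dimethyl-7-(3-methylbut-2-en-1-yl)chromane-6-carboxylic acid | OC(=O)c1cc2c(c(OCOC)c1CC=C(C)C)OC(C)(C)[C@@H](O[Si](C)(C)C(C)(C)C)C2
F4 | step 11 | [(3S)-3-[(tert-butyldimethylsilyl)oxy]-8-(methoxymethoxy)-2,2-dimethyl-7-(3-methylbut-2-en-1-yl)chroman-6-yl](1H-imidazol-1-yl)methanone | O=C(c1cc2c(c(OCOC)c1CC=C(C)C)OC(C)(C)[C@@H](O[Si](C)(C)C(C)(C)C)C2)n1ccnc1
F5 | step 11 | 3-[(3S)-3-[(tert-butyldimethylsilyl)oxy]-8-(methoxymethoxy)-2,2-dimethyl-7-(3-methylbut-2-en-1-yl)chroman-6-yl]-2-(methoxycarbonyl)-3-oxopropanoic acid | COC(=O)C(C(=O)O)C(=O)c1cc2c(c(OCOC)c1CC=C(C)C)OC(C)(C)[C@@H](O[Si](C)(C)C(C)(C)C)C2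
F6 | step 18 | (2S)-2-[(3S)-3-hydroxy-8-(methoxymethoxy)-2,2-dimethyl-7-(3-methylbut-2-en-1-yl)chroman-6-yl]-5,7-bis(methoxymethoxy)chroman-4-one | CC(C)=CCc1c([C@@H]2CC(=O)c3c(OCOC)cc(OCOC)cc3O2)cc2c(c1OCOC)OC(C)(C)[C@@H](O)C2
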